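**Retrosynthetic overview**
- Target ⇒ a tricyclic lactone–chromanone by two C–O hydrogenolyses: the 3-phenylpropanoyl ketone and the 7-OH are carried as a closed 2-phenylchroman-4-one ring, the 5-OH as a benzyl ether.
- Tricycle ⇒ two rings in one flask from a 2',6'-dihydroxy-4'-benzyloxychalcone and phenylpropynal: carbene-catalysed [3+3] annulation (lactone ring, sets C4), then oxa-Michael closure (chromanone ring).
- The para benzyl ether leaves only the oxygen ortho to the ketone for lactonisation, so only the 8-acyl lactone can form; the chromanone closure ties up the last free phenol.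
- Chalcone ⇒ Claisen–Schmidt condensation of para-monobenzylated 2',4',6'-trihydroxyacetophenone with benzaldehyde.
- Ring order: central arene bought; lactone first, chromanone second (same step); chromanone reopened in the last step.

Assumption: the (5aS,10bR) antipode of the aminoindanol-derived N-mesityl triazolium chloride is taken to give Si-face attack (4S); both antipodes are sold, so the other is used if the first run shows 4R.

**Step 1**
Reactants: 1 1-(2,4,6-trihydroxyphenyl)ethan-1-one
Product: 2 1-[4-(benzyloxy)-2,6-dihydroxyphenyl]ethan-1-one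
Conditions: BnBr (1.0 equiv), K2CO3 (1.05 equiv), acetone, 50 °C
Reagents that add atoms: benzyl bromide, BrCc1ccccc1
Why: Williamson ether synthesis in which the 4-OH, the only hydroxyl not hydrogen-bonded to the ketone and the most acidic, is alkylated selectively by one equivalent of base and bromide.

**Step 2**
Reactants: 2 1-[4-(benzyloxy)-2,6-dihydroxyphenyl]ethan-1-one; 3 benzaldehyde
Product: 4 (2E)-1-[4-(benzyloxy)-2,6-dihydroxyphenyl]-3-phenylprop-2-en-1-one
Conditions: KOH (50% aq., 10 equiv), EtOH, 0 °C to 23 °C, 36 h; then cold 2 M HCl to pH 3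
Reagents that add atoms: none
Why: Claisen–Schmidt aldol condensation, in which the phenoxide form does not cyclise in strong base, dehydration gives the E-alkene, and cold acidification releases the open chalcone (no stereocentre formed).

**Step 3**
Reactants: 4 (2E)-1-[4-(benzyloxy)-2,6-dihydroxyphenyl]-3-phenylprop-2-en-1-one; 5 3-phenylprop-2-ynal
Product: 7 (4S)-5-(benzyloxy)-4,8-diphenyl-3,4,8,9-tetrahydro-2H,10H-pyrano[2,3-f]chromene-2,10-dione, via lactone chalcone 6 (not isolated)
Conditions: (5aS,10bR)-aminoindanol N-mesityl triazolium chloride (10 mol%), toluene/THF 4:1, 40 °C, 24 h; then DBU (0.3 equiv), 23 °C, 2 h, same flask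
Reagents that add atoms: none
Why: Proposed new method: the carbene turns ynal 5 by internal redox into a catalyst-bound (E)-cinnamoyl azolium, one of the two equivalent phenols of 4 adds to it and a Coates–Claisen-type [3,3] shift (equivalent to Michael addition) forms C4–C4a on the Si face left open by the indane backbone (4S), acyl transfer to the same ortho oxygen closes the lactone (the para oxygen is benzylated) and frees the catalyst, and DBU then closes the remaining phenol onto the enone by 6-endo oxa-Michael addition (C8 uncontrolled, removed later); the closest known reaction types are the carbene-catalysed [3+3] annulation of ynals with naphthols and other stable enols and the base-mediated chalcone-to-flavanone isomerisation.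

**Step 4**
Reactants: 7 (4S)-5-(benzyloxy)-4,8-diphenyl-3,4,8,9-tetrahydro-2H,10H-pyrano[2,3-f]chromene-2,10-dione
Product: 8 (4S)-5,7-dihydroxy-4-phenyl-8-(3-phenylpropanoyl)-3,4-dihydro-2H-chromen-2-one
Conditions: H2 (1 atm), Pd/C (10 wt%), EtOAc/AcOH 20:1, 23 °C, stop after 2 equiv H2
Reagents that add atoms: none
Why: Catalytic hydrogenolysis cleaves the benzyl ether and the benzylic C8–O bond of the chromanone (a benzyl aryl ether beta to the ketone), which reopens that ring to the 3-phenylpropanoyl ketone and erases the C8 centre, while the lactone, the hindered chelated ketone and C4 (C–C bonds only, base-free so no acyl migration) are untouched.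

**Compound list**
1 | 1-(2,4,6-trihydroxyphenyl)ethan-1-one | CC(=O)c1c(O)cc(O)cc1O | starting material
2 | 1-[4-(benzyloxy)-2,6-dihydroxyphenyl]ethan-1-one | CC(=O)c1c(O)cc(OCc2ccccc2)cc1O | intermediate
3 | benzaldehyde | O=Cc1ccccc1 | starting material
4 | (2E)-1-[4-(benzyloxy)-2,6-dihydroxyphenyl]-3-phenylprop-2-en-1-one | O=C(/C=C/c1ccccc1)c1c(O)cc(OCc2ccccc2)cc1O | intermediate
5 | 3-phenylprop-2-ynal | O=CC#Cc1ccccc1 | starting material
6 | (4S)-5-(benzyloxy)-7-hydroxy-4-phenyl-8-[(2E)-3-phenylprop-2-enoyl]-3,4-dihydro-2H-chromen-2-one (lactone chalcone, not isolated) | O=C1C[C@@H](c2ccccc2)c2c(OCc3ccccc3)cc(O)c(C(=O)/C=C/c3ccccc3)c2O1 | intermediate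
7 | (4S)-5-(benzyloxy)-4,8-diphenyl-3,4,8,9-tetrahydro-2H,10H-pyrano[2,3-f]chromene-2,10-dione (both C8 epimers) | O=C1C[C@@H](c2ccccc2)c2c(OCc3ccccc3)cc3OC(c4ccccc4)CC(=O)c3c2O1 | intermediate
8 | (4S)-5,7-dihydroxy-4-phenyl-8-(3-phenylpropanoyl)-3,4-dihydro-2H-chromen-2-one | O=C1C[C@@H](c2ccccc2)c2c(O)cc(O)c(C(=O)CCc3ccccc3)c2O1 | target

**Totals**
Total steps: 4. Longest linear sequence: 4.

**Three steps most likely to fail**

Step 3 (most at risk). The acyl-deactivated phenol may be a sluggish carbon nucleophile, the aryl ynal may give modest ee or O-acylation, and the catalyst may engage the enone. The fallback sets out from compound 4 and comes back at compound 7. Chalcone 4 and (E)-cinnamaldehyde are combined with 2-[diphenyl(trimethylsilyloxy)methyl]pyrrolidine (20 mol%, the antipode that gives 4S) and benzoic acid in toluene. This iminium-catalysed Friedel–Crafts alkylation and hemiacetalisation, with DBU then added for the oxa-Michael closure, gives the lactol (4S)-5-(benzyloxy)-2-hydroxy-4,8-diphenyl-3,4,8,9-tetrahydro-2H,10H-pyrano[2,3-f]chromen-10-one F1. Its oxidation with PhI(OAc)2 and catalytic TEMPO in CH2Cl2 gives 7.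

Step 4. Hydrogenolysis of the chromanone C8–O bond may lag behind debenzylation or be overtaken by ketone reduction. The fallback sets out from compound 4 and comes back at compound 8. The alkene of 4 is reduced first with H2 and RhCl(PPh3)3 in toluene/EtOH, which keeps the benzyl ether and gives 1-[4-(benzyloxy)-2,6-dihydroxyphenyl]-3-phenylpropan-1-one F2. The carbene annulation with 5 (first stage of step 3, 1.0 equiv of 5) then gives (4S)-5-(benzyloxy)-7-hydroxy-4-phenyl-8-(3-phenylpropanoyl)-3,4-dihydro-2H-chromen-2-one F3. Simple O-debenzylation (H2, Pd/C, EtOAc) gives 8.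

Step 2. Condensation on the free diphenol can be slow, and the chalcone can ring-close on work-up. The fallback sets out from compound 2 and comes back at compound 4. One chelated hydroxyl is masked with MOMCl and i-Pr2NEt in CH2Cl2 to give 1-[4-(benzyloxy)-2-hydroxy-6-(methoxymethoxy)phenyl]ethan-1-one F4. Condensation with 3 (KOH, EtOH) gives (2E)-1-[4-(benzyloxy)-2-hydroxy-6-(methoxymethoxy)phenyl]-3-phenylprop-2-en-1-one F5. Brief treatment with HCl in MeOH at 23 °C removes the acetal and gives 4.

**Further compounds**
F1 | step 3 | (4S)-5-(benzyloxy)-2-hydroxy-4,8-diphenyl-3,4,8,9-tetrahydro-2H,10H-pyrano[2,3-f]chromen-10-one | OC1C[C@@H](c2ccccc2)c2c(OCc3ccccc3)cc3OC(c4ccccc4)CC(=O)c3c2O1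
F2 | step 4 | 1-[4-(benzyloxy)-2,6-dihydroxyphenyl]-3-phenylpropan-1-one | O=C(CCc1ccccc1)c1c(O)cc(OCc2ccccc2)cc1O
F3 | step 4 | (4S)-5-(benzyloxy)-7-hydroxy-4-phenyl-8-(3-phenylpropanoyl)-3,4-dihydro-2H-chromen-2-one | O=C1C[C@@H](c2ccccc2)c2c(OCc3ccccc3)cc(O)c(C(=O)CCc3ccccc3)c2O1
F4 | step 2 | 1-[4-(benzyloxy)-2-hydroxy-6-(methoxymethoxy)phenyl]ethan-1-one | CC(=O)c1c(O)cc(OCc2ccccc2)cc1OCOC
F5 | step 2 | (2E)-1-[4-(benzyloxy)-2-hydroxy-6-(methoxymethoxy)phenyl]-3-phenylprop-2-en-1-one | O=C(/C=C/c1ccccc1)c1c(O)cc(OCc2ccccc2)cc1OCOC
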